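**Remark on the chemistry.** Ring A is the acyl ring (C1 bears the ester carbonyl, C2 OH, C3 CHO, C4 OH, C5 H, C6 CH3). Ring B is the benzyl ring (C1' bears the free carboxyl, C2' OH, C3' CH3, C4' OH, C5' H, C6' the CH2O arm). Both starting materials are taken to be bought, and the formyl oxygen introduced in step 2 is taken to come from the hydrolytic work-up.

## The problem

Alectorialic acid (13) is a benzyl depside: the carboxyl of ring A is joined through a CH2–O–C(=O) bridge to C6' of ring B. It has no stereocentre, so the task is regiochemistry on two crowded benzene rings and the survival of a fragile set of groups. The weak points are the benzylic ester (which rules out hydrogenolysis once it exists), the aldehyde between two chelated phenols, and four free phenols. The worst is the C1' carboxyl ortho to the CH2O arm: the alcohol half of the ester exists on its own only as a phthalide, and in 13 the carboxylate can expel the ring A acid in a five-membered lactonisation. The ring A acid 5 is flanked at its carboxyl carbon by two ortho substituents and loses CO2 on heating, so the ester bond is better made by alkylating its carboxylate than by activating it. Whatever has to be removed after the C1' carboxyl is in place must come off without base, heat or hydrogen. The enabling feature is that ring B without its C1' carboxyl is the mirror-symmetric 3,5-dihydroxy-4-methylbenzyl unit. Its two open positions are equivalent, each ortho to one hydroxyl and para to the other, so iodine enters exactly where the carboxyl carbon belongs, and palladium with CO can turn that C–I bond into C–CO2H as the last act.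

## Retrosynthesis

**13 to 12.** The C1'–CO2H bond is cut first, which leads to the iodo ester 12. The neighbouring cuts fail while the carboxyl is present: cutting the ester at its acyl–O or its CH2–O bond would call for a ring B partner with a carboxyl next to a benzylic alcohol or leaving group, and that partner closes to the lactone. With the carboxyl absent, nothing in 12 or in any compound before it can lactonise. The forward reaction must insert CO only at the C–I bond and deliver the acid under conditions that four phenols, an aldehyde and a benzylic ester survive.

**12 to 11.** The two ring B phenols of 12 are traced back to the silyl ethers of 11. They are needed only because a benzylic bromide with free resorcinol hydroxyls would alkylate itself. The forward step must remove the silyl groups near neutrality so that the ester and aldehyde are untouched.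

**11 to 5 and 10.** The CH2–O bond of the bridge is cut to give haematommic acid 5 and the benzylic bromide 10. The alternative acyl–O cut would require activating the doubly ortho-substituted carboxyl of 5 in the presence of its own phenols and aldehyde. Alkylation moves the reacting centre to the unhindered benzylic carbon. The cut divides the molecule into two monocyclic halves of similar size. The forward reaction must alkylate the carboxylate only, not the acidic C4 hydroxyl.

**10 back to 6.** Bromide 10 comes from alcohol 9, 9 from ester 8 by reduction, and 8 from the iodo diphenol 7 by silylation. The C–I bond is cut at 7, leading to commercial methyl 3,5-dihydroxy-4-methylbenzoate (6). Iodinating here, not after the rings are joined, has three points in its favour: ring B is the only arene present, its ester tempers the resorcinol so that one iodine can be introduced, and ring A (itself open to halogenation at C5) never meets the iodinating agent. The forward reaction must stop at the mono-iodide; the two candidate positions are equivalent, so no regiochemical question arises.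

**5 back to 1.** Acid 5 is traced to its benzyl ester 4, which hydrogenolysis opens at room temperature without base or heat, before any benzylic bridge exists. The C3–CHO bond of 4 is cut, leading through the unisolated adduct 3 to benzyl orsellinate 2 and so to orsellinic acid (1). The forward formylation must choose C3, between the two hydroxyls, over C5.

## Roads not taken

**Alternative 1:** The cut runs through ring B itself, at C5'–C6' and C1'–C2'. The bis(silyloxy) diene A1 would add thermally to the alkynoate A2, which already carries a protected ring A acid on its propargylic oxygen. Aromatisation with loss of the ketene-acetal methoxy group and desilylation would give the tert-butyl ester A3.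
- Merits: the polarity of the two partners fixes the whole substitution pattern of ring B, no halogenation has to be stopped at one substitution, no CO is handled, and the carboxyl carbon is present from the start. In these respects it is as good as or better than the chosen plan.
- Weak points: ring A must carry two methoxymethyl ethers and a dioxolane before it can meet a silyl ketene acetal. A1 is moisture-sensitive, and its extra C-methyl group slows a cycloaddition that already needs heat. At the end a tert-butyl ester, two acetal ethers and a dioxolane must be removed with acid from a product whose free carboxyl sits beside the benzylic ester, so the lactonisation risk returns in the last operation under harsher conditions than a buffered carbonylation.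
- Comparison: the chosen plan buys ring B as an intact symmetric arene, never protects ring A after the acid is freed, and leaves nothing to remove after its key step.

**Alternative 2:** The cut is the C6'–CH2 bond. A palladium-catalysed Suzuki coupling of the potassium acyloxymethyltrifluoroborate A4 with the ring B aryl bromide A5 would give the fully protected ester A6.
- Merits: it is as convergent as the chosen plan, it needs no CO, and the carboxyl is carried as its tert-butyl ester from the start.
- Weak points: the bromine of A5 sits meta to both ring oxygens, where electrophilic bromination does not put it, so A5 needs an indirect preparation. The coupling runs in hot aqueous carbonate, which threatens the ester link and the free aldehyde of A4, and such trifluoroborates are established mainly for simple acyl groups. Four acetal ethers and the tert-butyl ester must then be removed with acid from the lactonisation-prone product.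
- Comparison: the chosen plan places its halogen where the ring's own polarity directs it (C1' is ortho and para to the hydroxyls) and ends with no protecting group left.

**Alternative 3:** The cut is the CH2–O bond, made with reversed polarity. The toluate A7, deprotonated at its C6' methyl by a lithium amide base, would attack the O–O bond of the diaroyl peroxide A8 to give A9.
- Merits: both rings come from orsellinate-type building blocks, as in the biogenesis, no transition metal is needed, and the bridge is made in one step from a methyl group.
- Weak points: half of A8, and with it half of the ring A material, is lost as the leaving group. A hindered, electron-rich diaroyl peroxide is awkward and hazardous to prepare. A benzylic anion can attack the peroxide carbonyl or transfer an electron in place of the wanted O-attack, and it can condense with the ester of its own product. Five acid-labile groups remain to be removed at the end.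
- Comparison: the chosen plan makes the same bridge by carboxylate alkylation, a far more dependable reaction that wastes nothing, and defers the carboxyl so that no acid deprotection follows.

Key step: step 10

## Route

Step 1
Reactants: 1 orsellinic acid (2,4-dihydroxy-6-methylbenzoic acid)
Product: 2 benzyl 2,4-dihydroxy-6-methylbenzoate (benzyl orsellinate)
Conditions: BnBr (1.05 equiv), KHCO3 (1.1 equiv), DMF, rt
Reagents that add atoms: benzyl bromide, BrCc1ccccc1
Why: Carboxylate O-alkylation (SN2); bicarbonate deprotonates only the carboxylic acid, so the phenols are not benzylated, and the absence of acid and heat avoids decarboxylation of 1.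

Step 2
Reactants: 2 benzyl 2,4-dihydroxy-6-methylbenzoate
Product: 4 benzyl 3-formyl-2,4-dihydroxy-6-methylbenzoate (benzyl haematommate), via chloro(methoxy)methyl arene 3 (not isolated)
Conditions: Cl2CHOMe (1.2 equiv), TiCl4 (2.2 equiv), CH2Cl2, −10 to 0 °C; then cold 1 M HCl
Reagents that add atoms: dichloromethyl methyl ether, COC(Cl)Cl; water, O
Why: Rieche formylation, an electrophilic aromatic substitution by the titanium-activated chloro(methoxy)carbenium ion; titanium bound to the phenolic oxygens delivers the electrophile to C3, the only position ortho to both hydroxyls, and chelation of the C2 hydroxyl to the ester further favours C3 over C5. The adduct 3 is hydrolysed to the aldehyde on aqueous work-up.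

Step 3
Reactants: 4 benzyl 3-formyl-2,4-dihydroxy-6-methylbenzoate
Product: 5 3-formyl-2,4-dihydroxy-6-methylbenzoic acid (haematommic acid)
Conditions: H2 (1 atm), 10% Pd/C, EtOAc, rt; stopped after uptake of one equivalent
Reagents that add atoms: none
Why: Hydrogenolysis of a benzyl ester over palladium on carbon; the doubly chelated aryl aldehyde is reduced much more slowly, and the neutral, unheated conditions spare the decarboxylation-prone acid.

Step 4
Reactants: 6 methyl 3,5-dihydroxy-4-methylbenzoate
Product: 7 methyl 3,5-dihydroxy-2-iodo-4-methylbenzoate
Conditions: N-iodosuccinimide (1.0 equiv), MeCN, −20 to 0 °C, dark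
Reagents that add atoms: N-iodosuccinimide, O=C1CCC(=O)N1I
Why: Electrophilic aromatic iodination of a phenol; the two open positions are equivalent and each is ortho to one hydroxyl and para to the other, and the ester tempers the ring so that one equivalent of reagent at low temperature should stop at the mono-iodide.

Step 5
Reactants: 7 methyl 3,5-dihydroxy-2-iodo-4-methylbenzoate
Product: 8 methyl 3,5-bis(tert-butyldimethylsilyloxy)-2-iodo-4-methylbenzoate
Conditions: TBSCl (2.6 equiv), imidazole (5 equiv), DMF, rt to 40 °C
Reagents that add atoms: tert-butyldimethylsilyl chloride, CC(C)(C)[Si](C)(C)Cl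
Why: Imidazole-promoted silylation of phenols; the hydroxyl between iodine and methyl is hindered, hence the excess of reagent and gentle warming.

Step 6
Reactants: 8 methyl 3,5-bis(tert-butyldimethylsilyloxy)-2-iodo-4-methylbenzoate
Product: 9 [3,5-bis(tert-butyldimethylsilyloxy)-2-iodo-4-methylphenyl]methanol
Conditions: i-Bu2AlH (2.5 equiv), CH2Cl2, −78 to 0 °C; aq. potassium sodium tartrate
Reagents that add atoms: none
Why: Hydride reduction of an ester to the primary alcohol; i-Bu2AlH at low temperature leaves the aryl iodide and the aryl silyl ethers untouched.

Step 7
Reactants: 9 [3,5-bis(tert-butyldimethylsilyloxy)-2-iodo-4-methylphenyl]methanol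
Product: 10 1-(bromomethyl)-3,5-bis(tert-butyldimethylsilyloxy)-2-iodo-4-methylbenzene
Conditions: CBr4 (1.3 equiv), PPh3 (1.3 equiv), CH2Cl2, 0 °C
Reagents that add atoms: carbon tetrabromide, BrC(Br)(Br)Br
Why: Appel bromination of a primary benzylic alcohol under neutral conditions that the silyl ethers and the iodide tolerate.

Step 8
Reactants: 10 1-(bromomethyl)-3,5-bis(tert-butyldimethylsilyloxy)-2-iodo-4-methylbenzene; 5 3-formyl-2,4-dihydroxy-6-methylbenzoic acid
Product: 11 [3,5-bis(tert-butyldimethylsilyloxy)-2-iodo-4-methylphenyl]methyl 3-formyl-2,4-dihydroxy-6-methylbenzoate
Conditions: KHCO3 (1.1 equiv), DMF, rt, dark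
Reagents that add atoms: none
Why: SN2 O-alkylation of a carboxylate by a primary benzylic bromide, the reaction type of step 1; just over one equivalent of bicarbonate ionises only the carboxylic acid, and the bond forms at the benzylic carbon, away from the hindered carboxyl carbon of 5.

Step 9
Reactants: 11 [3,5-bis(tert-butyldimethylsilyloxy)-2-iodo-4-methylphenyl]methyl 3-formyl-2,4-dihydroxy-6-methylbenzoate
Product: 12 (3,5-dihydroxy-2-iodo-4-methylphenyl)methyl 3-formyl-2,4-dihydroxy-6-methylbenzoate
Conditions: TBAF/AcOH (1:1, 2.5 equiv), THF, 0 °C
Reagents that add atoms: none
Why: Fluoride cleavage of aryl silyl ethers; the acetic acid buffer protonates each phenoxide as it forms, so the benzylic ester, the aldehyde and the aryl iodide are left alone.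

Step 10
Reactants: 12 (3,5-dihydroxy-2-iodo-4-methylphenyl)methyl 3-formyl-2,4-dihydroxy-6-methylbenzoate
Product: 13 alectorialic acid
Conditions: Pd(OAc)2 (5 mol %), Xantphos (6 mol %), CO (1 atm), KOAc (3 equiv), 1,4-dioxane/H2O 4:1, 45 °C; then cold aq. citric acid to pH 3, EtOAc
Reagents that add atoms: carbon monoxide, [C-]#[O+]; water, O
Why: Palladium-catalysed hydroxycarbonylation of an aryl iodide, a known reaction type. Pd(OAc)2 (divalent palladium) is reduced in the flask to Xantphos-bound zerovalent palladium, which inserts into the C1'–I bond, the only carbon–halogen bond of 12. CO then inserts to give the aroylpalladium iodide, and acetate and water cleave it (directly or through the mixed anhydride) to the C1' carboxylic acid while KOAc takes up the hydrogen iodide. One skeletal bond (C1'–CO2H) forms, no ring closes and no stereocentre is created. The selectivity needed is chemoselectivity: oxidative addition must touch only the C–I bond, which at 45 °C is far more reactive towards zerovalent palladium than the benzylic C–O bond or the formyl C–H bond, and the acylpalladium must be taken by water and not by a phenol. The large molar excess of water, the weak acetate base (which leaves the ring B phenols largely protonated) and the chelation of both ring A hydroxyls to the formyl and ester carbonyls should secure this. The wide bite angle of Xantphos favours CO insertion and acyl transfer at one atmosphere and low temperature. Together with the buffered aqueous medium and the cold acidic work-up, this should keep displacement of the ring A carboxylate by the new ortho carboxylate (phthalide formation) to a minimum.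

## Compound list

1 | orsellinic acid (2,4-dihydroxy-6-methylbenzoic acid) | Cc1cc(O)cc(O)c1C(=O)O | starting material
2 | benzyl 2,4-dihydroxy-6-methylbenzoate (benzyl orsellinate) | Cc1cc(O)cc(O)c1C(=O)OCc1ccccc1 | intermediate
3 | benzyl 3-[chloro(methoxy)methyl]-2,4-dihydroxy-6-methylbenzoate (Rieche adduct before hydrolysis, not isolated) | COC(Cl)c1c(O)cc(C)c(C(=O)OCc2ccccc2)c1O | intermediate
4 | benzyl 3-formyl-2,4-dihydroxy-6-methylbenzoate (benzyl haematommate) | Cc1cc(O)c(C=O)c(O)c1C(=O)OCc1ccccc1 | intermediate
5 | 3-formyl-2,4-dihydroxy-6-methylbenzoic acid (haematommic acid) | Cc1cc(O)c(C=O)c(O)c1C(=O)O | intermediate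
6 | methyl 3,5-dihydroxy-4-methylbenzoate | COC(=O)c1cc(O)c(C)c(O)c1 | starting material
7 | methyl 3,5-dihydroxy-2-iodo-4-methylbenzoate | COC(=O)c1cc(O)c(C)c(O)c1I | intermediate
8 | methyl 3,5-bis(tert-butyldimethylsilyloxy)-2-iodo-4-methylbenzoate | COC(=O)c1cc(O[Si](C)(C)C(C)(C)C)c(C)c(O[Si](C)(C)C(C)(C)C)c1I | intermediate
9 | [3,5-bis(tert-butyldimethylsilyloxy)-2-iodo-4-methylphenyl]methanol | Cc1c(O[Si](C)(C)C(C)(C)C)cc(CO)c(I)c1O[Si](C)(C)C(C)(C)C | intermediate
10 | 1-(bromomethyl)-3,5-bis(tert-butyldimethylsilyloxy)-2-iodo-4-methylbenzene | Cc1c(O[Si](C)(C)C(C)(C)C)cc(CBr)c(I)c1O[Si](C)(C)C(C)(C)C | intermediate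
11 | [3,5-bis(tert-butyldimethylsilyloxy)-2-iodo-4-methylphenyl]methyl 3-formyl-2,4-dihydroxy-6-methylbenzoate | Cc1cc(O)c(C=O)c(O)c1C(=O)OCc1cc(O[Si](C)(C)C(C)(C)C)c(C)c(O[Si](C)(C)C(C)(C)C)c1I | intermediate
12 | (3,5-dihydroxy-2-iodo-4-methylphenyl)methyl 3-formyl-2,4-dihydroxy-6-methylbenzoate | Cc1cc(O)c(C=O)c(O)c1C(=O)OCc1cc(O)c(C)c(O)c1I | intermediate
13 | alectorialic acid | Cc1cc(O)c(C=O)c(O)c1C(=O)OCc1cc(O)c(C)c(O)c1C(=O)O | target

## Step count and risks

Total: 10 steps. Longest linear sequence: 7 steps (6 to 13, steps 4 to 10). The ring A branch (steps 1 to 3) joins at step 8.

**Step 10 (key step).**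
- What may go wrong: capture of the aroylpalladium by a ring B phenoxide of a second molecule in place of water, reductive loss of iodine through a palladium hydride formed from CO and water, and lactonisation of the product with loss of the ring A acid if the mixture is warmed or left basic.
- Why: the C–I bond is flanked on both sides, so carbonylation is slow relative to these side paths, and the product carries its carboxylate next to the benzylic ester.
- Fallback: the carbonylation is moved one step earlier. It sets out from 11, which under the same palladium, CO and water system should give 2,4-bis(tert-butyldimethylsilyloxy)-6-[(3-formyl-2,4-dihydroxy-6-methylbenzoyl)oxymethyl]-3-methylbenzoic acid F1. In F1 both ring B phenols are masked and the new carboxyl is shielded. Acidic fluoride (HF·pyridine, THF, 0 °C), under which the carboxyl stays protonated, should then remove the silyl groups, and the route is rejoined at 13.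

**Step 2.**
- What may go wrong: poor regioselectivity, with formylation at C5 or at both open positions, because C5 is also ortho and para to the two hydroxyls.
- Fallback: C5 is blocked first. It sets out from 2, which is brominated with N-bromosuccinimide at the position para to the chelated hydroxyl to give benzyl 5-bromo-2,4-dihydroxy-6-methylbenzoate F2. Rieche formylation can then take only C3 and should give, through benzyl 5-bromo-3-[chloro(methoxy)methyl]-2,4-dihydroxy-6-methylbenzoate F3 (not isolated), benzyl 5-bromo-3-formyl-2,4-dihydroxy-6-methylbenzoate F4. Hydrogenolysis over Pd/C with NaOAc removes the benzyl ester and the bromine together, and the route is rejoined at 5.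

**Step 4.**
- What may go wrong: over-iodination at the second equivalent position, because the first iodine twists the ester out of conjugation and so hardly deactivates the ring.
- Fallback: the order of protection and iodination is reversed. It sets out from 6, which is silylated to methyl 3,5-bis(tert-butyldimethylsilyloxy)-4-methylbenzoate F5 and reduced with i-Bu2AlH to [3,5-bis(tert-butyldimethylsilyloxy)-4-methylphenyl]methanol F6. Iodination of F6 with N-iodosuccinimide and catalytic trifluoroacetic acid should be slower and should stop after one substitution, since the silyl ethers are weaker donors and screen the remaining site. The route is rejoined at 9.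

**Step 8.**
- What may go wrong: alkylation of the acidic C4 hydroxyl of 5 in competition with the carboxylate, premature loss of the aryl silyl groups of 10 in DMF with bicarbonate followed by self-alkylation of the bromide, and decarboxylation of 5 before it reacts.
- Fallback: the alcohol is activated in place of the bromide, with no base present. It sets out from 9 and 5, which are joined by Mitsunobu esterification (PPh3, diisopropyl azodicarboxylate, THF, 0 °C). The carboxylic acid, by far the most acidic pronucleophile, should attack the oxyphosphonium ion at the benzylic carbon, and the route is rejoined at 11. This fallback makes no compound outside the list (F0).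

## Further compounds

F1 | step 10 | 2,4-bis(tert-butyldimethylsilyloxy)-6-[(3-formyl-2,4-dihydroxy-6-methylbenzoyl)oxymethyl]-3-methylbenzoic acid | Cc1cc(O)c(C=O)c(O)c1C(=O)OCc1cc(O[Si](C)(C)C(C)(C)C)c(C)c(O[Si](C)(C)C(C)(C)C)c1C(=O)O
F2 | step 2 | benzyl 5-bromo-2,4-dihydroxy-6-methylbenzoate | Cc1c(Br)c(O)cc(O)c1C(=O)OCc1ccccc1
F3 | step 2 | benzyl 5-bromo-3-[chloro(methoxy)methyl]-2,4-dihydroxy-6-methylbenzoate | COC(Cl)c1c(O)c(Br)c(C)c(C(=O)OCc2ccccc2)c1O
F4 | step 2 | benzyl 5-bromo-3-formyl-2,4-dihydroxy-6-methylbenzoate | Cc1c(Br)c(O)c(C=O)c(O)c1C(=O)OCc1ccccc1
F5 | step 4 | methyl 3,5-bis(tert-butyldimethylsilyloxy)-4-methylbenzoate | COC(=O)c1cc(O[Si](C)(C)C(C)(C)C)c(C)c(O[Si](C)(C)C(C)(C)C)c1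
F6 | step 4 | [3,5-bis(tert-butyldimethylsilyloxy)-4-methylphenyl]methanol | Cc1c(O[Si](C)(C)C(C)(C)C)cc(CO)cc1O[Si](C)(C)C(C)(C)C
F0 | step 8 | none | none
A1 | alternative 1 | 1-methoxy-2-methyl-1,3-bis(trimethylsilyloxy)buta-1,3-diene | COC(O[Si](C)(C)C)=C(C)C(=C)O[Si](C)(C)C
A2 | alternative 1 | tert-butyl 4-{[3-(1,3-dioxolan-2-yl)-2,4-bis(methoxymethoxy)-6-methylbenzoyl]oxy}but-2-ynoate | CC(C)(C)OC(=O)C#CCOC(=O)c1c(C)cc(OCOC)c(C2OCCO2)c1OCOC
A3 | alternative 1 | tert-butyl ester of alectorialic acid with ring A as its bis(methoxymethyl) ether and dioxolane | CC(C)(C)OC(=O)c1c(O)c(C)c(O)cc1COC(=O)c1c(C)cc(OCOC)c(C2OCCO2)c1OCOC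
A4 | alternative 2 | potassium {[3-formyl-2,4-bis(methoxymethoxy)-6-methylbenzoyl]oxymethyl}trifluoroborate | Cc1cc(OCOC)c(C=O)c(OCOC)c1C(=O)OC[B-](F)(F)F.[K+]
A5 | alternative 2 | tert-butyl 6-bromo-2,4-bis(methoxymethoxy)-3-methylbenzoate | CC(C)(C)OC(=O)c1c(Br)cc(OCOC)c(C)c1OCOC
A6 | alternative 2 | tert-butyl ester of alectorialic acid tetrakis(methoxymethyl) ether | Cc1cc(OCOC)c(C=O)c(OCOC)c1C(=O)OCc1cc(OCOC)c(C)c(OCOC)c1C(=O)OC(C)(C)C
A7 | alternative 3 | tert-butyl 2,4-bis(methoxymethoxy)-3,6-dimethylbenzoate | CC(C)(C)OC(=O)c1c(C)cc(OCOC)c(C)c1OCOC
A8 | alternative 3 | bis[3-(1,3-dioxolan-2-yl)-2,4-bis(methoxymethoxy)-6-methylbenzoyl] peroxide | Cc1cc(OCOC)c(C2OCCO2)c(OCOC)c1C(=O)OOC(=O)c1c(C)cc(OCOC)c(C2OCCO2)c1OCOC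
A9 | alternative 3 | tert-butyl ester of alectorialic acid as its tetrakis(methoxymethyl) ether and ring A dioxolane | Cc1cc(OCOC)c(C2OCCO2)c(OCOC)c1C(=O)OCc1cc(OCOC)c(C)c(OCOC)c1C(=O)OC(C)(C)C
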